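## Structural features

Sanggenol A is a flavanone. A 5,7-dihydroxylated benzene ring A is fused through C4a and C8a to the dihydropyranone ring C, and C2 of ring C carries ring B, a resorcinol with a geranyl chain at C3' between the hydroxyls at C2' and C4'. C2 (S) is the only stereocentre, so only one absolute configuration has to be controlled and no relative one. That centre is a benzylic ether carbon next to the enolisable C3 methylene and ortho/para to two phenolic oxygens. Base opens ring C to the 2'-hydroxychalcone (retro-oxa-Michael, or through a quinone methide once a ring B phenol is free) and acid can ionise C2–O1; either event racemises the compound. The geranyl chain has two trisubstituted alkenes (the 2,3-alkene E) and a benzylic–allylic methylene, which excludes hydrogenolysis, strong protic or Lewis acids (chroman formation with the flanking phenols), electrophilic halogen and strong oxidants. The difficulty is therefore to set C2 by catalysis and then carry it, with the geranyl group, through ring construction and deprotection without base or strong acid at the stereocentre. The key step uses the fact that O1, C2, C3, C4, C4a and C8a are the six ring atoms of a 2-aryl-2,3-dihydro-4H-pyran-4-one, the cyclocondensation product of an aryl aldehyde and a 1-alkoxy-3-silyloxybutadiene. The vinylogous ester C4a=C8a of that ring is then the two-carbon anchor on which C5–C8 of ring A are assembled.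

## Logic of the disconnections

20 ⇒ 19. The two aryl ester C–O bonds on ring B are cut. The last step must be a near-neutral unmasking, since base opens ring C and acid cyclises the geranyl chain onto the freed phenols. Aryl esters allow this, and because they are electron-poor they also keep C2–O1 from ionising in every earlier acidic step. The forward step must cleave the esters without building up phenoxide.

19 ⇒ 17 (through 18). The C4a–C5 bond, the last bond of ring A, is cut. In 17 the carbons C5–C8 hang from C8a as a masked acetoacetyl unit at exactly the oxidation level of the arene, so ring A forms by isomerisation alone, without oxidant, base or acid. The phloroglucinol ring is thereby reduced to a vinylogous ester plus a heat-labile acylketene precursor. The forward step needs the unmasked acylketene to be captured by C4a and not by oxygen or a second molecule.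

17 ⇒ 12 + 15. The C8–C8a bond is cut. C8a is the electrophilic β-carbon of the vinylogous ester in 12 and 15 is a γ-nucleophilic four-carbon unit; conjugate addition and re-oxidation of C4a–C8a give the substituted vinylogous ester. This separates the stereodefined ring from an achiral C4 reagent. The forward step needs γ-selectivity of the dienolate, dehydrogenation from a regiodefined enol silane, and an intact C2–O1 bond under a silyl Lewis acid.

15 ⇒ 13. The O–Si bond is cut, leading back to a commercial heterocycle. The forward step needs kinetic γ-deprotonation and O-silylation.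

12 ⇒ 9 + 10 (key disconnection). C2–C3 and O1–C8a are cut, which removes ring C and the only stereocentre in one operation and leaves an achiral aldehyde and a commercial diene. The forward step needs enantiofacial control by a chiral Lewis acid, and a ring closure that does not ionise the new benzylic C–O bond.

9 ⇒ 8 ⇒ 7. The ester C–O bonds are cut, then the phenols are reconnected to acetal ethers. The aryllithium chemistry that builds 7 needs base-stable, ortho-directing acetal ethers, whereas everything from the key step onward is better served by electron-poor, Lewis-acid-inert esters. The exchange is placed at the aldehyde, where both phenols are deactivated by the formyl group and acidic acetal cleavage next to the geranyl chain is least hazardous. The cost is two steps.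

7 ⇒ 5. The aryl–CHO bond is cut. The forward step needs ortho-lithiation next to an acetal ether (only one kind of ring position is available) in preference to deprotonation of the benzylic–allylic CH2.

5 ⇒ 2 + 3. The aryl–CH2 bond at C3' is cut. The position between the two acetal ethers is the most acidic ring site, and allylation must be SN2 with retention of the E-alkene.

2 ⇒ 1. The two acetal O–C bonds are cut, leading to the commercial diphenol.

## Other disconnections considered

Alternative 1: The C4–C4a bond is cut, so ring C would be closed last by intramolecular Friedel–Crafts acylation. In the forward direction the (S)-β-aryloxy acid A1, activated as a mixed trifluoroacetic anhydride or acid chloride, acylates its own trioxygenated ring next to the ether oxygen and gives flavanone A2.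
- In its favour: ring A comes from the aromatic pool, and the ring being acylated is symmetric about the ether oxygen, so there is no regiochemical question. The route should be one or two steps shorter than the chosen one; on step economy and on ring A regiochemistry it is the better plan.
- Equal to the chosen plan: the ring B acetates of A2 serve the same purpose as in 9.
- Against it here: the stereocentre of A1 is a benzylic aryl ether β to an activated acyl group, so the acylating medium can expel the phenol (giving a cinnamoyl derivative) or ionise C2–O. The ring A acetal ethers and the geranyl alkenes must also survive an acylium ion and strong acid.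
- A1 itself requires etherification of a chiral benzylic alcohol by a hindered phenol with clean inversion, which is unreliable at a benzylic centre.
- Mechanistically it is weaker: its key step is the one that endangers C2, whereas in the chosen plan C2 is made by a catalyst and never sits next to an activated acyl group.

Alternative 2: The C2–C3 bond is cut. The diazomethyl ketone A3 is decomposed by a chiral dirhodium tetracarboxylate such as the Rh2(PTTL)4 antipode that gives the 2S configuration, and the carbenoid inserts into the benzylic C–H bond next to the ether oxygen, closing ring C and setting C2 in flavanone A4.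
- In its favour: the stereocentre arises in a catalytic, essentially neutral step from an achiral benzyl ether that can be assembled convergently, and ring A is again bought. In convergence and step count it is equal to or slightly better than the chosen plan, and like it relies on catalyst control alone.
- Against it here: an acceptor-only carbenoid next to an ether oxygen can form an oxonium ylide and undergo a [1,2]-benzyl shift to a benzofuranone. It can also cyclopropanate the electron-rich geranyl alkenes of a second molecule or add to an arene.
- Closure to a six-membered ring by 1,6-insertion is less favoured than the usual five-membered closure, and enantioselectivity for this ring size is typically moderate.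
- A3 must be made from a hindered 2,6-dioxygenated benzoic acid derivative by a hazardous diazoalkane acylation.
- Structurally both plans carry the same sensitive groups. Mechanistically the chosen cyclocondensation has one activated electrophile, while the carbenoid has several competing partners in the same molecule.

Alternative 3: The O1–C8a bond is cut. The (S)-configured 1,3-diol A5, brominated at C8a, is cyclised with CuI, a phenanthroline ligand and Cs2CO3 so that the C2 hydroxyl is arylated and flavan-4-ol A6 forms. Oxidation at C4 and acetal removal would follow.
- In its favour: no bond to the stereocentre is made or broken in the ring closure, so a configuration set earlier in the open chain is carried over unchanged. The closure is chemoselective because arylation of the C4 hydroxyl would give a four-membered ring. On stereochemical security of the ring closure it is equal to or better than the chosen plan.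
- Against it here: the aryl bromide is very electron-rich and ortho-substituted, so the coupling should need prolonged heating with carbonate base, while the C4 benzylic alcohol on a trioxygenated ring eliminates or ionises easily.
- The plan needs an extra oxidation, a brominated ring A building block and four acetal ethers whose final removal is acidic. In step count it is longer than the chosen plan by the oxidation-state adjustment.
- Mechanistically it is sound but demanding on this substrate. Structurally it leaves ring B electron-rich throughout, which the chosen plan avoids.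

Key step: step 6

Remark on nomenclature: geranyl = (2E)-3,7-dimethylocta-2,6-dien-1-yl; flavanone atom labels (O1, C2, C3, C4, C4a, C5–C8, C8a; primed numbers for ring B) are used for the same atoms in all intermediates.

Assumption: (S)-BINOL is taken as the ligand enantiomer that directs the diene to the Si face of 9, by analogy with BINOL–titanium allylations and aldol additions of aromatic aldehydes. If the first run shows the opposite sense, (R)-BINOL is used with no other change.

## Route

Step 1
Reactants: 1 resorcinol (benzene-1,3-diol)
Product: 2 1,3-bis(methoxymethoxy)benzene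
Conditions: NaH (2.4 equiv), MOMCl (2.3 equiv), DMF, 0 °C → rt
Reagents that add atoms: chloromethyl methyl ether, COCCl
Why: Williamson-type O-alkylation of the bis-phenoxide; the acetal ethers are base-stable and serve as the directing groups for both lithiations that follow.

Step 2
Reactants: 2 1,3-bis(methoxymethoxy)benzene; 3 geranyl bromide [(2E)-1-bromo-3,7-dimethylocta-2,6-diene]
Product: 5 2-geranyl-1,3-bis(methoxymethoxy)benzene, via aryllithium 4 (not isolated)
Conditions: n-BuLi, THF, 0 °C → rt; CuI (10 mol%), 3, −78 °C → rt
Reagents that add atoms: none
Why: Directed ortho-metalation removes the hydrogen between the two acetal ethers, the most acidic ring position; CuI-catalysed SN2 allylation of the aryllithium should keep the E-alkene and suppress SN2′ attack.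

Step 3
Reactants: 5 2-geranyl-1,3-bis(methoxymethoxy)benzene
Product: 7 3-geranyl-2,4-bis(methoxymethoxy)benzaldehyde, via aryllithium 6 (not isolated)
Conditions: n-BuLi, TMEDA, THF, −20 → 0 °C; DMF, −78 °C → rt; H2O
Reagents that add atoms: N,N-dimethylformamide, CN(C)C=O
Why: Second directed ortho-metalation next to an acetal ether (the two open ortho positions are equivalent, the third ring position is meta to both ethers), then formylation of the aryllithium with DMF.

Step 4
Reactants: 7 3-geranyl-2,4-bis(methoxymethoxy)benzaldehyde
Product: 8 3-geranyl-2,4-dihydroxybenzaldehyde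
Conditions: 2 M aq. HCl, MeOH–THF, rt
Reagents that add atoms: none
Why: Acid-catalysed acetal exchange with methanol; both phenols are deactivated by the formyl group (one is hydrogen-bonded to it), so addition to the geranyl alkenes should not compete at room temperature.

Step 5
Reactants: 8 3-geranyl-2,4-dihydroxybenzaldehyde
Product: 9 2,4-diacetoxy-3-geranylbenzaldehyde (4-formyl-2-geranyl-1,3-phenylene diacetate)
Conditions: Ac2O, pyridine, DMAP (cat.), 0 °C → rt
Reagents that add atoms: acetic anhydride, CC(=O)OC(C)=O
Why: Standard DMAP-catalysed O-acetylation. The acetates are chosen because a 2,4-dialkoxyphenyl group would make the future C2–O1 bond ionisable under the Lewis and Brønsted acids of steps 6 and 8, and because they can be removed at the end near neutral pH.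

Step 6
Reactants: 9 2,4-diacetoxy-3-geranylbenzaldehyde; 10 (E)-1-methoxy-3-(trimethylsilyloxy)buta-1,3-diene
Product: 12 2-geranyl-4-[(2S)-4-oxo-3,4-dihydro-2H-pyran-2-yl]-1,3-phenylene diacetate, via silyl aldol adduct 11 (not isolated)
Conditions: Ti(OiPr)4 (10 mol%), (S)-BINOL (20 mol%), 4 Å MS, toluene, 0 °C; then CF3CO2H (10 mol%), CH2Cl2, 0 °C
Reagents that add atoms: none
Why: The tetravalent titanium–BINOL complex binds the formyl oxygen of 9 and the terminal CH2 of 10 adds to the carbonyl carbon (the Mukaiyama aldol pathway of the formal hetero-Diels–Alder reaction), forming C2–C3 and giving silyl aldol 11. Catalytic acid then lets the C2 oxygen add to the β-methoxy enone and expel methanol, a 6-endo-trig conjugate addition–elimination that forms O1–C8a and closes ring C as vinylogous ester 12. The closest known reaction type is the chiral-Lewis-acid-catalysed cyclocondensation of aromatic aldehydes with 1-methoxy-3-silyloxybutadienes to 2-aryl-2,3-dihydro-4H-pyran-4-ones. C2 is the only new stereocentre and is controlled by the catalyst alone: the (S)-ligand is expected to shield the Re face so that the diene adds to the Si face, which corresponds to S because O1 > aryl > C3. Regiochemistry follows from the polarisation of 10 (nucleophilic CH2 terminus, methoxy-bearing carbon becoming C8a), and chemoselectivity from the aldehyde being the only Lewis-acid-activated electrophile, the aryl acetates being inert to the silyl enol ether. The step needs high enantiofacial selectivity and no later ionisation of the new C2–O bond; the acetates make the aldehyde more electrophilic, remove the chelating ortho ether oxygen, and make the benzylic cation too poor to form during the acidic ring closure.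

Step 7
Reactants: 13 2,2,6-trimethyl-4H-1,3-dioxin-4-one
Product: 15 2,2-dimethyl-4-methylidene-6-(trimethylsilyloxy)-4H-1,3-dioxine, via lithium dienolate 14 (not isolated)
Conditions: LDA, THF, −78 °C; Me3SiCl, −78 °C → rt
Reagents that add atoms: chlorotrimethylsilane, C[Si](C)(C)Cl
Why: Kinetic γ-deprotonation of the vinylogous ester and O-silylation of the dienolate, the standard preparation of this silyl dienol ether (a masked acetoacetate γ-anion).

Step 8
Reactants: 12 2-geranyl-4-[(2S)-4-oxo-3,4-dihydro-2H-pyran-2-yl]-1,3-phenylene diacetate; 15 2,2-dimethyl-4-methylidene-6-(trimethylsilyloxy)-4H-1,3-dioxine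
Product: 17 2-geranyl-4-{(2S)-6-[(2,2-dimethyl-4-oxo-4H-1,3-dioxin-6-yl)methyl]-4-oxo-3,4-dihydro-2H-pyran-2-yl}-1,3-phenylene diacetate, via silyl enol ether 16 (not isolated)
Conditions: TMSOTf (20 mol%), CH2Cl2, −78 °C; Et3N, evaporate; Pd(OAc)2 (1.1 equiv), MeCN, rt
Reagents that add atoms: none
Why: Catalytic TMSOTf silylates the carbonyl of 12 to a 4-silyloxy oxocarbenium ion, and 15 attacks C8a through its γ-carbon (vinylogous Mukaiyama–Michael addition) and passes on its silyl group, giving the regiodefined enol silane 16. Pd(OAc)2 then restores the C4a=C8a double bond by Saegusa–Ito oxidation, so that C8 ends up on an intact vinylogous ester at the oxidation level of the arene. The transient C8a stereocentre is erased, C2 is not involved, and acetates, dioxinone and the trisubstituted alkenes should be inert.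

Step 9
Reactants: 17 2-geranyl-4-{(2S)-6-[(2,2-dimethyl-4-oxo-4H-1,3-dioxin-6-yl)methyl]-4-oxo-3,4-dihydro-2H-pyran-2-yl}-1,3-phenylene diacetate
Product: 19 4-[(2S)-5,7-dihydroxy-4-oxo-3,4-dihydro-2H-chromen-2-yl]-2-geranyl-1,3-phenylene diacetate, via acylketene 18 (not isolated)
Conditions: toluene (0.005 M), 110 °C
Reagents that add atoms: none
Why: Proposed new method: at 110 °C the dioxinone of 17 should lose acetone by retro-[4+2] to give acylketene 18, whose C8 enol is a hydroxy-dienylketene (C4a=C8a–C8=C7(OH)–C6=C5=O) set up for 6π-electrocyclisation, which forms C4a–C5; tautomerisation then gives the 5,7-dihydroxy arene with no base or acid and without touching C2. The closest known reaction types are the thermal dioxinone-to-acylketene fragmentation with intramolecular capture and the dienylketene electrocyclisation–tautomerisation that ends vinylketene benzannulations. Attack by O1 is unproductive because the acetate-deactivated benzylic group cannot leave, and high dilution disfavours bimolecular capture of the ketene.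

Step 10
Reactants: 19 4-[(2S)-5,7-dihydroxy-4-oxo-3,4-dihydro-2H-chromen-2-yl]-2-geranyl-1,3-phenylene diacetate
Product: 20 sanggenol A, (2S)-2-(3-geranyl-2,4-dihydroxyphenyl)-5,7-dihydroxy-2,3-dihydro-4H-chromen-4-one
Conditions: NH4OAc (10 equiv), MeOH–H2O (4:1), rt, N2
Reagents that add atoms: none
Why: Ammonium acetate in aqueous methanol is a near-neutral transesterification medium for aryl acetates. It avoids the base that would open ring C through the chalcone or a quinone methide and the acid that would cyclise the geranyl chain onto the freed phenols, so the C2 configuration should be retained.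

## Compound list

1 | resorcinol (benzene-1,3-diol) | Oc1cccc(O)c1 | starting material
2 | 1,3-bis(methoxymethoxy)benzene | COCOc1cccc(OCOC)c1 | intermediate
3 | geranyl bromide, (2E)-1-bromo-3,7-dimethylocta-2,6-diene | CC(C)=CCC/C(C)=C/CBr | starting material
4 | [2,6-bis(methoxymethoxy)phenyl]lithium, formed in situ | COCOc1cccc(OCOC)c1[Li] | intermediate
5 | 2-[(2E)-3,7-dimethylocta-2,6-dien-1-yl]-1,3-bis(methoxymethoxy)benzene | CC(C)=CCC/C(C)=C/Cc1c(OCOC)cccc1OCOC | intermediate
6 | {3-[(2E)-3,7-dimethylocta-2,6-dien-1-yl]-2,4-bis(methoxymethoxy)phenyl}lithium, formed in situ | CC(C)=CCC/C(C)=C/Cc1c(OCOC)ccc([Li])c1OCOC | intermediate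
7 | 3-[(2E)-3,7-dimethylocta-2,6-dien-1-yl]-2,4-bis(methoxymethoxy)benzaldehyde | CC(C)=CCC/C(C)=C/Cc1c(OCOC)ccc(C=O)c1OCOC | intermediate
8 | 3-[(2E)-3,7-dimethylocta-2,6-dien-1-yl]-2,4-dihydroxybenzaldehyde | CC(C)=CCC/C(C)=C/Cc1c(O)ccc(C=O)c1O | intermediate
9 | 2-[(2E)-3,7-dimethylocta-2,6-dien-1-yl]-4-formyl-1,3-phenylene diacetate | CC(C)=CCC/C(C)=C/Cc1c(OC(C)=O)ccc(C=O)c1OC(C)=O | intermediate
10 | (E)-1-methoxy-3-(trimethylsilyloxy)buta-1,3-diene | CO/C=C/C(=C)O[Si](C)(C)C | starting material
11 | 2-geranyl-4-[(1S,4E)-5-methoxy-3-oxo-1-(trimethylsilyloxy)pent-4-en-1-yl]-1,3-phenylene diacetate, formed in situ | CC(C)=CCC/C(C)=C/Cc1c(OC(C)=O)ccc([C@H](CC(=O)/C=C/OC)O[Si](C)(C)C)c1OC(C)=O | intermediate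
12 | 2-geranyl-4-[(2S)-4-oxo-3,4-dihydro-2H-pyran-2-yl]-1,3-phenylene diacetate | CC(C)=CCC/C(C)=C/Cc1c(OC(C)=O)ccc([C@@H]2CC(=O)C=CO2)c1OC(C)=O | intermediate
13 | 2,2,6-trimethyl-4H-1,3-dioxin-4-one | CC1=CC(=O)OC(C)(C)O1 | starting material
14 | lithium 2,2-dimethyl-6-methylidene-6H-1,3-dioxin-4-olate, formed in situ | [Li]OC1=CC(=C)OC(C)(C)O1 | intermediate
15 | 2,2-dimethyl-4-methylidene-6-(trimethylsilyloxy)-4H-1,3-dioxine | C=C1C=C(O[Si](C)(C)C)OC(C)(C)O1 | intermediate
16 | 2-geranyl-4-{(2S)-6-[(2,2-dimethyl-4-oxo-4H-1,3-dioxin-6-yl)methyl]-4-(trimethylsilyloxy)-3,6-dihydro-2H-pyran-2-yl}-1,3-phenylene diacetate, mixture of C6 epimers, formed in situ | CC(C)=CCC/C(C)=C/Cc1c(OC(C)=O)ccc([C@@H]2CC(O[Si](C)(C)C)=CC(CC3=CC(=O)OC(C)(C)O3)O2)c1OC(C)=O | intermediate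
17 | 2-geranyl-4-{(2S)-6-[(2,2-dimethyl-4-oxo-4H-1,3-dioxin-6-yl)methyl]-4-oxo-3,4-dihydro-2H-pyran-2-yl}-1,3-phenylene diacetate | CC(C)=CCC/C(C)=C/Cc1c(OC(C)=O)ccc([C@@H]2CC(=O)C=C(CC3=CC(=O)OC(C)(C)O3)O2)c1OC(C)=O | intermediate
18 | 2-geranyl-4-[(2S)-6-(2,4-dioxobut-3-en-1-yl)-4-oxo-3,4-dihydro-2H-pyran-2-yl]-1,3-phenylene diacetate (acylketene), formed in situ | CC(C)=CCC/C(C)=C/Cc1c(OC(C)=O)ccc([C@@H]2CC(=O)C=C(CC(=O)C=C=O)O2)c1OC(C)=O | intermediate
19 | 4-[(2S)-5,7-dihydroxy-4-oxo-3,4-dihydro-2H-chromen-2-yl]-2-geranyl-1,3-phenylene diacetate | CC(C)=CCC/C(C)=C/Cc1c(OC(C)=O)ccc([C@@H]2CC(=O)c3c(O)cc(O)cc3O2)c1OC(C)=O | intermediate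
20 | sanggenol A, (2S)-2-{3-[(2E)-3,7-dimethylocta-2,6-dien-1-yl]-2,4-dihydroxyphenyl}-5,7-dihydroxy-2,3-dihydro-4H-chromen-4-one | CC(C)=CCC/C(C)=C/Cc1c(O)ccc([C@@H]2CC(=O)c3c(O)cc(O)cc3O2)c1O | target

## Step count and least certain steps

Total steps: 10. Longest linear sequence: 9 steps (steps 1–6 and 8–10, from 1 to 20); step 7 is a one-step branch.

Step 9 (proposed new method). The most likely failure is interception of the acylketene before the C4a–C5 bond forms: bimolecular capture by phenols of product already present or by a second ketene, or decomposition if enolisation towards C8 is slow. The fallback uses known chemistry, sets out from 17 and returns at 19. Compound 17 is heated in toluene containing methanol, so that the acylketene is captured by the alcohol, the most reliable reaction of dioxinones. This gives the β-keto ester methyl 4-[(2S)-2-(2,4-diacetoxy-3-geranylphenyl)-4-oxo-3,4-dihydro-2H-pyran-6-yl]-3-oxobutanoate F1. Ring A is then closed by an intramolecular Claisen condensation with one equivalent of NaH in THF (0 °C → rt, acetic acid quench): deprotonation at C8 lets C4a attack the ester, the mode by which polyketo esters give acylphloroglucinols, and the methoxide released is consumed by the acidic product. This route is held in reserve because an alkoxide can transfer acetyl groups; any acetate lost there is of no consequence for step 10.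

Step 6 (key step). The most likely failures are insufficient enantiofacial discrimination with the ortho-substituted aldehyde, and acetyl transfer from the ortho acetate to the titanium aldolate or to isopropoxide before silylation, which would consume catalyst. The fallback sets out from 9 and returns at 12, and replaces Lewis-acid catalysis by a hydrogen-bond-catalysed concerted cycloaddition with a more reactive diene, so that no metal alkoxide is formed. Commercial (E)-3-(tert-butyldimethylsilyloxy)-N,N-dimethylbuta-1,3-dien-1-amine is combined with 9 in toluene at −78 → −40 °C in the presence of a tetra(1-naphthyl)-TADDOL (20 mol%, the enantiomer that directs the diene to the Si face). This should give the cycloadduct 2-geranyl-4-[(2S)-4-(tert-butyldimethylsilyloxy)-6-(dimethylamino)-3,6-dihydro-2H-pyran-2-yl]-1,3-phenylene diacetate F2. Acetyl chloride in CH2Cl2 at −78 °C then removes the amino and silyl groups without protic acid and gives 12.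

Step 8. The most likely failures are loss of the labile silyl group from 16 during the solvent change, so that the dehydrogenation loses its regiocontrol or stops at the saturated ketone, and β-alkoxide elimination from the palladium enolate with opening of ring C. The fallback sets out from 12 and returns at 17, and replaces the palladium dehydrosilylation by selenoxide syn-elimination. After the conjugate addition, PhSeCl is added at −78 °C to the cold solution of 16, giving the α-selanyl ketone 2-geranyl-4-{(2S)-6-[(2,2-dimethyl-4-oxo-4H-1,3-dioxin-6-yl)methyl]-4-oxo-5-(phenylselanyl)tetrahydro-2H-pyran-2-yl}-1,3-phenylene diacetate F3. NaIO4 in aqueous THF (0 °C → rt) oxidises it to the corresponding selenoxide F4, which eliminates across C4a–C8a to 17; selenium is expected to enter trans to the new C8 substituent and therefore cis to the C8a hydrogen that has to be removed.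

Step 3. The most likely failure is competing deprotonation at the benzylic–allylic CH2 of the geranyl chain, leading to chain-functionalised or alkene-isomerised material. The fallback sets out from 2 and returns at aryllithium 6, and fixes the formylation site with a halogen before the geranyl group is present. NBS (MeCN, 0 °C) converts 2 into 1-bromo-2,4-bis(methoxymethoxy)benzene F5. LDA (THF, −78 °C) removes the hydrogen between the two acetal ethers to give [3-bromo-2,6-bis(methoxymethoxy)phenyl]lithium F6, and CuI-catalysed allylation with 3 gives 1-bromo-3-geranyl-2,4-bis(methoxymethoxy)benzene F7. Bromine–lithium exchange with n-BuLi at −78 °C, which is faster than any deprotonation, delivers 6, and this is quenched with DMF as in step 3.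

## Further compounds

F1 | step 9 | methyl 4-[(2S)-2-(2,4-diacetoxy-3-geranylphenyl)-4-oxo-3,4-dihydro-2H-pyran-6-yl]-3-oxobutanoate | CC(C)=CCC/C(C)=C/Cc1c(OC(C)=O)ccc([C@@H]2CC(=O)C=C(CC(=O)CC(=O)OC)O2)c1OC(C)=O
F2 | step 6 | 2-geranyl-4-[(2S)-4-(tert-butyldimethylsilyloxy)-6-(dimethylamino)-3,6-dihydro-2H-pyran-2-yl]-1,3-phenylene diacetate | CC(C)=CCC/C(C)=C/Cc1c(OC(C)=O)ccc([C@@H]2CC(O[Si](C)(C)C(C)(C)C)=CC(N(C)C)O2)c1OC(C)=O
F3 | step 8 | 2-geranyl-4-{(2S)-6-[(2,2-dimethyl-4-oxo-4H-1,3-dioxin-6-yl)methyl]-4-oxo-5-(phenylselanyl)tetrahydro-2H-pyran-2-yl}-1,3-phenylene diacetate | CC(C)=CCC/C(C)=C/Cc1c(OC(C)=O)ccc([C@@H]2CC(=O)C([Se]c3ccccc3)C(CC3=CC(=O)OC(C)(C)O3)O2)c1OC(C)=O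
F4 | step 8 | 2-geranyl-4-{(2S)-6-[(2,2-dimethyl-4-oxo-4H-1,3-dioxin-6-yl)methyl]-4-oxo-5-(phenylseleninyl)tetrahydro-2H-pyran-2-yl}-1,3-phenylene diacetate | CC(C)=CCC/C(C)=C/Cc1c(OC(C)=O)ccc([C@@H]2CC(=O)C([Se](=O)c3ccccc3)C(CC3=CC(=O)OC(C)(C)O3)O2)c1OC(C)=O
F5 | step 3 | 1-bromo-2,4-bis(methoxymethoxy)benzene | COCOc1ccc(Br)c(OCOC)c1
F6 | step 3 | [3-bromo-2,6-bis(methoxymethoxy)phenyl]lithium | COCOc1ccc(Br)c(OCOC)c1[Li]
F7 | step 3 | 1-bromo-3-[(2E)-3,7-dimethylocta-2,6-dien-1-yl]-2,4-bis(methoxymethoxy)benzene | CC(C)=CCC/C(C)=C/Cc1c(OCOC)ccc(Br)c1OCOC
A1 | alternative 1 | (3S)-3-(2,4-diacetoxy-3-geranylphenyl)-3-[3,5-bis(methoxymethoxy)phenoxy]propanoic acid | CC(C)=CCC/C(C)=C/Cc1c(OC(C)=O)ccc([C@H](CC(=O)O)Oc2cc(OCOC)cc(OCOC)c2)c1OC(C)=O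
A2 | alternative 1 | (2S)-2-(2,4-diacetoxy-3-geranylphenyl)-5,7-bis(methoxymethoxy)chroman-4-one | CC(C)=CCC/C(C)=C/Cc1c(OC(C)=O)ccc([C@@H]2CC(=O)c3c(OCOC)cc(OCOC)cc3O2)c1OC(C)=O
A3 | alternative 2 | 2-diazo-1-{2-[3-geranyl-2,4-bis(methoxymethoxy)benzyloxy]-4,6-bis(triisopropylsilyloxy)phenyl}ethanone | CC(C)=CCC/C(C)=C/Cc1c(OCOC)ccc(COc2cc(O[Si](C(C)C)(C(C)C)C(C)C)cc(O[Si](C(C)C)(C(C)C)C(C)C)c2C(=O)C=[N+]=[N-])c1OCOC
A4 | alternative 2 | (2S)-2-[3-geranyl-2,4-bis(methoxymethoxy)phenyl]-5,7-bis(triisopropylsilyloxy)chroman-4-one | CC(C)=CCC/C(C)=C/Cc1c(OCOC)ccc([C@@H]2CC(=O)c3c(O[Si](C(C)C)(C(C)C)C(C)C)cc(O[Si](C(C)C)(C(C)C)C(C)C)cc3O2)c1OCOC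
A5 | alternative 3 | (1S)-1-[3-geranyl-2,4-bis(methoxymethoxy)phenyl]-3-[2-bromo-4,6-bis(methoxymethoxy)phenyl]propane-1,3-diol | CC(C)=CCC/C(C)=C/Cc1c(OCOC)ccc([C@@H](O)CC(O)c2c(Br)cc(OCOC)cc2OCOC)c1OCOC
A6 | alternative 3 | (2S)-2-[3-geranyl-2,4-bis(methoxymethoxy)phenyl]-5,7-bis(methoxymethoxy)chroman-4-ol | CC(C)=CCC/C(C)=C/Cc1c(OCOC)ccc([C@@H]2CC(O)c3c(OCOC)cc(OCOC)cc3O2)c1OCOC
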